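**Plan**
- **Cuts:** first the six O-alkyl bonds. Then, in the 8-linked isoflavone (unit 2, primed atoms), O1'–C2'/C2'–C3' (one carbon) and C4'–C4a' (the arylacetyl group). Then C8'–C8a' and C6'–C7' of its ring A, and last C6–C8', back to a 6-iodoisoflavone.
- **Enabling feature:** ring A of unit 2 (C4a', C5', C6', C7', C8', C8a') is a phloroglucinol ring. Its C8' holds C6 of unit 1 between the oxygen-bearing C7' and C8a'. This is a 2-aryl-3,5-dialkoxyphenol, the pattern that a 3-alkoxyvinylketene and an aryl alkoxyalkyne assemble.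
- **Forward:** genistein supplies rings A, B and C of unit 1, and C6 is iodinated and alkynylated. Ring A of unit 2 is grown on the alkyne, ring B arrives with the arylacetyl group, ring C is closed with one carbon, and global dealkylation ends the route.
- **Stereochemistry:** the target has no stereocentre and nothing has to be controlled.

Key step: step 7

Assumption: the SMILES gives no descriptor for the hindered C6–C8' axis, so the axis is formed and carried as the racemate.
Shorthand: IsoF = 5,7-dimethoxy-3-(4-methoxyphenyl)-4-oxochromen-6-yl. Unprimed chromenone atoms belong to the 6-linked unit 1 and primed ones to the 8-linked unit 2.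

Step 1
Reactants: 1 genistein
Product: 2 5-hydroxy-7-methoxy-3-(4-methoxyphenyl)chromen-4-one
Conditions: MeI (2.2 equiv), K2CO3, acetone, reflux
Reagents that add atoms: iodomethane, CI
Why: Williamson O-methylation reaches only the two free phenols, because the 5-OH is tied up in a hydrogen bond to C4=O and does not react with a weak base and two equivalents of MeI.

Step 2
Reactants: 2 5-hydroxy-7-methoxy-3-(4-methoxyphenyl)chromen-4-one
Product: 3 5-hydroxy-6-iodo-7-methoxy-3-(4-methoxyphenyl)chromen-4-one
Conditions: BnMe3N·ICl2 (1.05 equiv), CaCO3, CH2Cl2–MeOH, rt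
Reagents that add atoms: benzyltrimethylammonium dichloroiodate, C[N+](C)(C)Cc1ccccc1.Cl[I-]Cl
Why: Electrophilic aromatic iodination with buffered dichloroiodate is known to attack 5-hydroxy-7-alkoxy flavonoid A rings at C6, ortho to the chelated phenol, and the anisole ring is too unreactive to compete.

Step 3
Reactants: 3 5-hydroxy-6-iodo-7-methoxy-3-(4-methoxyphenyl)chromen-4-one
Product: 4 6-iodo-5,7-dimethoxy-3-(4-methoxyphenyl)chromen-4-one
Conditions: MeI (excess), K2CO3, DMF, 50 °C
Reagents that add atoms: iodomethane, CI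
Why: Williamson methylation in a polar solvent with excess MeI overcomes the chelation of the 5-OH, and the cap keeps this oxygen from later attacking the neighbouring alkyne or a ketene.

Step 4
Reactants: 5 chloroacetaldehyde dimethyl acetal
Product: 7 tributyl(methoxyethynyl)stannane, via lithium methoxyacetylide 6 (not isolated)
Conditions: Et2NH, n-BuLi (3.1 equiv), THF, 0 °C; 5, 0 °C → rt; Bu3SnCl, −78 °C → rt; distillation
Reagents that add atoms: tributyltin chloride, CCCC[Sn](Cl)(CCCC)CCCC
Why: Base-induced double elimination (MeOH, then HCl) followed by deprotonation is the standard in-flask source of an alkoxyacetylide, and stannylation at carbon turns it into a distillable, salt-free alkynyl donor.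

Step 5
Reactants: 4 6-iodo-5,7-dimethoxy-3-(4-methoxyphenyl)chromen-4-one; 7 tributyl(methoxyethynyl)stannane
Product: 8 6-(methoxyethynyl)-5,7-dimethoxy-3-(4-methoxyphenyl)chromen-4-one
Conditions: Pd(PPh3)4 (5 mol %), PhMe, 80 °C; chromatography on Et3N-deactivated SiO2
Reagents that add atoms: none
Why: In this Stille coupling the alkynyl group is the fastest-transferring stannane ligand and is slim enough to enter between the two ortho-methoxy groups, while the neutral, amine-free and proton-free medium spares both the acid-labile ynol ether and the base-labile pyranone.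

Step 6
Reactants: 9 acetyl chloride; 10 ethoxyacetylene
Product: 12 3-ethoxycyclobut-2-en-1-one, via ketene 11 (not isolated)
Conditions: Et3N, Et2O, 0 °C → rt, 9 added slowly to 10 and Et3N
Reagents that add atoms: none
Why: Dehydrochlorination releases ketene, which the strongly nucleophilic ynol ether intercepts in a regioselective [2+2] cycloaddition (unsubstituted alkyne carbon to the ketene carbonyl carbon), the classical entry to 3-alkoxycyclobutenones.

Step 7
Reactants: 8 6-(methoxyethynyl)-5,7-dimethoxy-3-(4-methoxyphenyl)chromen-4-one; 12 3-ethoxycyclobut-2-en-1-one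
Product: 17 6-(4-ethoxy-2-hydroxy-6-methoxyphenyl)-5,7-dimethoxy-3-(4-methoxyphenyl)chromen-4-one, via vinylketene 13 (not isolated), via vinylcyclobutenone adduct 14 (not isolated), via dienylketene 15 (not isolated), via cyclohexadienone tautomer 16 (not isolated)
Conditions: 12 (3 equiv, in portions), PhMe, sealed tube, 110 → 140 °C; then K2CO3, MeOH, rt
Reagents that add atoms: none
Why: This is a Danheiser benzannulation of a cyclobutenone with an alkoxyalkyne, the known route to resorcinol monoethers: heat opens 12 by conrotatory 4π electrocyclic cleavage of C1–C4 to vinylketene 13, whose ketene C=C adds [2+2] to the ynol ether of 8 to give 14. Reversible 4π opening of 14 passes through dienylketene 15 with the ethoxyvinyl arm turned toward the ketene carbon, and ring A of unit 2, the only ring that remains, is closed by disrotatory 6π electrocyclization (C4a'–C8a') to dienone 16, which enolizes irreversibly to phenol 17. The one selectivity needed is the orientation of the alkyne: its aryl-bearing carbon must bond to the ketene carbonyl carbon (C8'–C8a') and its methoxy-bearing carbon to the ketene α-carbon (C7'–C6'), which the oxygen lone pair secures by making the aryl-bearing carbon the nucleophilic terminus, so that OH and OMe come to flank C8'; since C6' and C4a' both end as CH, nothing else can vary. The ynol ether is a methyl ether because it has no β-hydrogen and so cannot lose an alkene by retro-ene fragmentation in the temperature range that the push–pull stabilised cyclobutenone needs for opening. The crowded axis costs little because the two ortho-methoxy groups of unit 1 face a rod-shaped alkyne when the first bond forms and the second arene is built only afterwards; no stereocentre survives (C4 of 14 becomes sp2) and the axis forms racemic. The carbonate–methanol treatment frees any phenol that excess 13 has esterified.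

Step 8
Reactants: 17 6-(4-ethoxy-2-hydroxy-6-methoxyphenyl)-5,7-dimethoxy-3-(4-methoxyphenyl)chromen-4-one; 18 4-methoxyphenylacetic acid
Product: 19 6-{4-ethoxy-2-hydroxy-6-methoxy-3-[2-(4-methoxyphenyl)acetyl]phenyl}-5,7-dimethoxy-3-(4-methoxyphenyl)chromen-4-one
Conditions: BF3·OEt2 (solvent), 85 °C; aq NaOAc
Reagents that add atoms: none
Why: In this BF3-mediated Friedel–Crafts/Fries-type acylation of a phloroglucinol monophenol, O-acylation and ortho shift end in the boron-chelated o-hydroxyketone as the thermodynamic sink, so the acyl group settles at C4a' beside the free OH and not at C6', while the BF3-complexed chromenone ring of unit 1 is deactivated.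

Step 9
Reactants: 19 6-{4-ethoxy-2-hydroxy-6-methoxy-3-[2-(4-methoxyphenyl)acetyl]phenyl}-5,7-dimethoxy-3-(4-methoxyphenyl)chromen-4-one
Product: 21 5-ethoxy-7-methoxy-3-(4-methoxyphenyl)-8-[5,7-dimethoxy-3-(4-methoxyphenyl)-4-oxochromen-6-yl]chromen-4-one, via enaminone 20 (not isolated)
Conditions: Me2NCH(OMe)2 (4 equiv), PhMe, 100 °C
Reagents that add atoms: N,N-dimethylformamide dimethyl acetal, COC(OC)N(C)C
Why: Condensation of the amide acetal with the doubly activated CH2 gives an enaminone whose β-carbon is attacked by the ortho phenol with loss of Me2NH, the standard deoxybenzoin-to-isoflavone ring closure.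

Step 10
Reactants: 21 5-ethoxy-7-methoxy-3-(4-methoxyphenyl)-8-[5,7-dimethoxy-3-(4-methoxyphenyl)-4-oxochromen-6-yl]chromen-4-one
Product: 22 5,7-dihydroxy-3-(4-hydroxyphenyl)-6-[5,7-dihydroxy-3-(4-hydroxyphenyl)-4-oxochromen-8-yl]chromen-4-one (6,8'-bigenistein)
Conditions: BBr3 (15 equiv), CH2Cl2, −78 °C → rt; then ice–H2O
Reagents that add atoms: none
Why: Lewis-acid ether cleavage with excess BBr3, established for peralkylated biflavonoids, removes the five methyl groups and the ethyl group at or below room temperature and avoids hot protic acid, which could open the pyranone of unit 2 and reclose it on O5' (Wessely–Moser shift of the linkage from C8' to C6').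

**Compound list**
1 | genistein | O=c1c(-c2ccc(O)cc2)coc2cc(O)cc(O)c12 | starting material
2 | 5-hydroxy-7-methoxy-3-(4-methoxyphenyl)chromen-4-one | COc1ccc(cc1)-c1coc2cc(OC)cc(O)c2c1=O | intermediate
3 | 5-hydroxy-6-iodo-7-methoxy-3-(4-methoxyphenyl)chromen-4-one | COc1ccc(cc1)-c1coc2cc(OC)c(I)c(O)c2c1=O | intermediate
4 | 6-iodo-5,7-dimethoxy-3-(4-methoxyphenyl)chromen-4-one | COc1ccc(cc1)-c1coc2cc(OC)c(I)c(OC)c2c1=O | intermediate
5 | chloroacetaldehyde dimethyl acetal (2-chloro-1,1-dimethoxyethane) | COC(CCl)OC | starting material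
6 | lithium methoxyacetylide | [Li]C#COC | intermediate
7 | tributyl(methoxyethynyl)stannane | CCCC[Sn](CCCC)(CCCC)C#COC | intermediate
8 | 6-(methoxyethynyl)-5,7-dimethoxy-3-(4-methoxyphenyl)chromen-4-one | COC#Cc1c(OC)cc2occ(-c3ccc(OC)cc3)c(=O)c2c1OC | intermediate
9 | acetyl chloride | CC(Cl)=O | starting material
10 | ethoxyacetylene | CCOC#C | starting material
11 | ketene | C=C=O | intermediate
12 | 3-ethoxycyclobut-2-en-1-one | CCOC1=CC(=O)C1 | intermediate
13 | 3-ethoxybuta-1,3-dien-1-one (3-ethoxyvinylketene) | C=C(OCC)C=C=O | intermediate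
14 | 4-(1-ethoxyethenyl)-3-methoxy-2-IsoF-cyclobut-2-en-1-one (racemic) | C=C(OCC)C1C(=O)C(=C1OC)c1c(OC)cc2occ(-c3ccc(OC)cc3)c(=O)c2c1OC | intermediate
15 | 5-ethoxy-3-methoxy-2-IsoF-hexa-1,3,5-trien-1-one, with C2 and the ethoxyvinyl group cis on C3=C4 | C=C(OCC)/C=C(OC)\C(=C=O)c1c(OC)cc2occ(-c3ccc(OC)cc3)c(=O)c2c1OC | intermediate
16 | 5-ethoxy-3-methoxy-2-IsoF-cyclohexa-2,4-dien-1-one | CCOC1=CC(OC)=C(C(=O)C1)c1c(OC)cc2occ(-c3ccc(OC)cc3)c(=O)c2c1OC | intermediate
17 | 6-(4-ethoxy-2-hydroxy-6-methoxyphenyl)-5,7-dimethoxy-3-(4-methoxyphenyl)chromen-4-one | CCOc1cc(O)c(c(OC)c1)-c1c(OC)cc2occ(-c3ccc(OC)cc3)c(=O)c2c1OC | intermediate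
18 | 4-methoxyphenylacetic acid | COc1ccc(CC(=O)O)cc1 | starting material
19 | 6-{4-ethoxy-2-hydroxy-6-methoxy-3-[2-(4-methoxyphenyl)acetyl]phenyl}-5,7-dimethoxy-3-(4-methoxyphenyl)chromen-4-one | CCOc1cc(OC)c(c(O)c1C(=O)Cc1ccc(OC)cc1)-c1c(OC)cc2occ(-c3ccc(OC)cc3)c(=O)c2c1OC | intermediate
20 | 6-{3-[3-(dimethylamino)-2-(4-methoxyphenyl)prop-2-enoyl]-4-ethoxy-2-hydroxy-6-methoxyphenyl}-5,7-dimethoxy-3-(4-methoxyphenyl)chromen-4-one (labile C=C geometry) | CCOc1cc(OC)c(c(O)c1C(=O)C(=CN(C)C)c1ccc(OC)cc1)-c1c(OC)cc2occ(-c3ccc(OC)cc3)c(=O)c2c1OC | intermediate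
21 | 5-ethoxy-7-methoxy-3-(4-methoxyphenyl)-8-[5,7-dimethoxy-3-(4-methoxyphenyl)-4-oxochromen-6-yl]chromen-4-one | CCOc1cc(OC)c(-c2c(OC)cc3occ(-c4ccc(OC)cc4)c(=O)c3c2OC)c2occ(-c3ccc(OC)cc3)c(=O)c12 | intermediate
22 | 5,7-dihydroxy-3-(4-hydroxyphenyl)-6-[5,7-dihydroxy-3-(4-hydroxyphenyl)-4-oxochromen-8-yl]chromen-4-one (6,8'-bigenistein) | O=c1c(-c2ccc(O)cc2)coc2cc(O)c(-c3c(O)cc(O)c4c(=O)c(-c5ccc(O)cc5)coc34)c(O)c12 | target

**Total step count:** 10.
**Longest linear sequence:** 8 (steps 1, 2, 3, 5, 7, 8, 9, 10).

**Steps most likely to fail**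

**Step 7.**
- What may go wrong: the push–pull stabilised cyclobutenone may open slowly. At the temperature required, the vinylketene would then oligomerise faster than the crowded alkyne traps it.
- Fallback, from 8 back to 17: the same vinylketene 13 is generated at room temperature by a photochemical Wolff rearrangement, the diazo ketone variant of the benzannulation.
- Ethyl vinyl ether is lithiated with t-BuLi in THF to (1-ethoxyethenyl)lithium F1. Acylation with N-methoxy-N-methylacetamide and an NH4Cl quench give 3-ethoxybut-3-en-2-one F2.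
- LiN(SiMe3)2 and CF3CO2CH2CF3 give 5-ethoxy-1,1,1-trifluorohex-5-ene-2,4-dione F3. MsN3 with Et3N in MeCN converts it by detrifluoroacetylative diazo transfer to 1-diazo-3-ethoxybut-3-en-2-one F4.
- This diazo ketone is irradiated at 365 nm, where the isoflavone hardly absorbs, together with 8 in CH2Cl2. Brief heating in toluene then carries the material through 14, 15 and 16 to 17.

**Step 8.**
- What may go wrong: acylation may occur at C6' between the two ether oxygens instead of at C4a'. The bulky, enolisable arylacetyl group may transfer sluggishly beside the crowded axis. Peri ethers may erode on long heating in BF3·OEt2.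
- Fallback, from 17 back to 21: the small acetyl group is installed first and the aryl ring is attached last by cross-coupling.
- Ac2O in BF3·OEt2 at 60 °C (acetate formation, then Fries shift) gives 6-(3-acetyl-4-ethoxy-2-hydroxy-6-methoxyphenyl)-5,7-dimethoxy-3-(4-methoxyphenyl)chromen-4-one F5.
- Me2NCH(OMe)2 converts it to 6-{3-[(E)-3-(dimethylamino)prop-2-enoyl]-4-ethoxy-2-hydroxy-6-methoxyphenyl}-5,7-dimethoxy-3-(4-methoxyphenyl)chromen-4-one F6.
- I2 in CHCl3 cyclises this enaminone to 6-(5-ethoxy-3-iodo-7-methoxy-4-oxochromen-8-yl)-5,7-dimethoxy-3-(4-methoxyphenyl)chromen-4-one F7.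
- Suzuki–Miyaura coupling with 4-methoxyphenylboronic acid (Pd(PPh3)4, K2CO3, dioxane–H2O) delivers 21.
- A wrongly acetylated isomer has no ortho hydroxyl, cannot cyclise, and is removed on the way.

**Step 6.**
- What may go wrong: ketene may self-condense and acetyl chloride may acylate directly, both outrunning the cycloaddition. The ammonium salt may also protonate the ynol ether.
- Fallback, from 10 back to 12: the more electrophilic, non-dimerising dichloroketene F8 is generated from trichloroacetyl chloride and Zn–Cu couple in Et2O in the presence of 10.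
- This gives 4,4-dichloro-3-ethoxycyclobut-2-en-1-one F9.
- Reductive dechlorination with Zn dust, AcOH and TMEDA in EtOH then gives 12.

**Further compounds**
F1 | step 7 | (1-ethoxyethenyl)lithium | [Li]C(=C)OCC
F2 | step 7 | 3-ethoxybut-3-en-2-one | C=C(OCC)C(C)=O
F3 | step 7 | 5-ethoxy-1,1,1-trifluorohex-5-ene-2,4-dione | C=C(OCC)C(=O)CC(=O)C(F)(F)F
F4 | step 7 | 1-diazo-3-ethoxybut-3-en-2-one | C=C(OCC)C(=O)C=[N+]=[N-]
F5 | step 8 | 6-(3-acetyl-4-ethoxy-2-hydroxy-6-methoxyphenyl)-5,7-dimethoxy-3-(4-methoxyphenyl)chromen-4-one | CCOc1cc(OC)c(c(O)c1C(C)=O)-c1c(OC)cc2occ(-c3ccc(OC)cc3)c(=O)c2c1OC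
F6 | step 8 | 6-{3-[(E)-3-(dimethylamino)prop-2-enoyl]-4-ethoxy-2-hydroxy-6-methoxyphenyl}-5,7-dimethoxy-3-(4-methoxyphenyl)chromen-4-one | CCOc1cc(OC)c(c(O)c1C(=O)/C=C/N(C)C)-c1c(OC)cc2occ(-c3ccc(OC)cc3)c(=O)c2c1OC
F7 | step 8 | 6-(5-ethoxy-3-iodo-7-methoxy-4-oxochromen-8-yl)-5,7-dimethoxy-3-(4-methoxyphenyl)chromen-4-one | CCOc1cc(OC)c(-c2c(OC)cc3occ(-c4ccc(OC)cc4)c(=O)c3c2OC)c2occ(I)c(=O)c12
F8 | step 6 | dichloroketene | ClC(Cl)=C=O
F9 | step 6 | 4,4-dichloro-3-ethoxycyclobut-2-en-1-one | CCOC1=CC(=O)C1(Cl)Cl
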